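**Assumption:** germacrane numbering (C1–C15) is used for all ten-membered-ring compounds, and the required (1R,10R) oxirane is taken to be the face reached by peripheral attack on the 1(10)-alkene.

## Retrosynthetic overview

1. Last operations: epoxidation of C1=C10, C8 acylation with (2R,3R)-epoxyangelic acid (Sharpless epoxidation of angelyl alcohol), C3 benzoylation.
2. α-Methylene-γ-lactone: palladium cyclocarbonylation of a C7-ethynyl/C6-hydroxyl pair (C12 from CO), not an allylation/lactonisation.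
3. Key step: the ten-membered ring is not closed by macrocyclisation but made by anionic oxy-Cope ring expansion of a 1,2-dialkenylcyclohexenol. The chair sets 1(10)E, keeps 4Z and sets C8; peripheral protonation and reduction set C7 and C6.
4. Cyclohexenol: 4-silyloxy-isopiperitenone (from (S)-carvone; supplies C3) plus a β-alkoxy alkenyllithium built from 4-methoxybenzyl alcohol, trichloroethylene and a silyl bromoalkyne.
5. Ring order: cyclohexene (chiral pool) → cyclodecadiene (oxy-Cope) → γ-lactone (carbonylation) → oxirane (last).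

## Route

Step 1
Reactants: 1 (S)-(+)-carvone
Product: 2 (1S,4S,6S)-1-methyl-4-(prop-1-en-2-yl)-7-oxabicyclo[4.1.0]heptan-2-one
Conditions: 35% H2O2, NaOH (0.3 equiv), MeOH, 0 °C
Reagents that add atoms: hydrogen peroxide, OO
Why: Weitz–Scheffer nucleophilic epoxidation of the enone; hydroperoxide adds axially at the β-carbon anti to the isopropenyl group, so the oxirane forms trans to it as one diastereomer.

Step 2
Reactants: 2 carvone oxide
Product: 5 (1S,5R)-2-methyl-5-(prop-1-en-2-yl)cyclohex-2-en-1-ol, via epoxy hydrazone 3 (not isolated), via alkenyl diazene 4 (not isolated)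
Conditions: N2H4·H2O (3 equiv), AcOH (0.2 equiv), MeOH, 0 °C → rt
Reagents that add atoms: none
Why: Wharton transposition; the hydrazone opens the oxirane to an alkenyl diazene that loses N2, and the C–O bond of the former epoxide is kept, so the new carbinol (C3 of the target, S) is trans to the isopropenyl group.

Step 3
Reactants: 5 (1S,5R)-trans-carveol
Product: 6 tert-butyl(dimethyl){[(1S,5R)-2-methyl-5-(prop-1-en-2-yl)cyclohex-2-en-1-yl]oxy}silane
Conditions: TBSCl, imidazole, DMF, rt
Reagents that add atoms: tert-butyldimethylsilyl chloride, CC(C)(C)[Si](C)(C)Cl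
Why: standard silyl ether protection of the secondary allylic alcohol; no stereocentre is touched.

Step 4
Reactants: 6 silyl ether of trans-carveol
Product: 7 (4S,6R)-4-[(tert-butyldimethylsilyl)oxy]-3-methyl-6-(prop-1-en-2-yl)cyclohex-2-en-1-one
Conditions: Rh2(cap)4 (1 mol%; cap = caprolactamate), t-BuOOH (5 equiv), K2CO3 (0.5 equiv), CH2Cl2, rt
Reagents that add atoms: tert-butyl hydroperoxide, CC(C)(C)OO
Why: dirhodium-catalysed radical allylic C–H oxidation (tert-butylperoxyl H-abstraction, mixed peroxide, collapse to ketone) at the only ring CH2 allylic to the trisubstituted alkene gives the conjugated enone; both stereocentres are untouched, the isopropenyl group staying equatorial and trans to the pseudoaxial silyloxy group.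

Step 5
Reactants: 8 4-methoxybenzyl alcohol; 9 trichloroethylene
Product: 11 1-({[(E)-1,2-dichloroethenyl]oxy}methyl)-4-methoxybenzene, via dichloroacetylene 10 (not isolated)
Conditions: KH (2 equiv), THF, 0 °C; then 9, −50 °C → rt
Reagents that add atoms: none
Why: first stage of the Greene ynol ether synthesis; base-induced loss of HCl gives dichloroacetylene, the alkoxide adds anti to it and protonation gives the dichlorovinyl ether.

Step 6
Reactants: 11 dichlorovinyl ether; 12 (bromoethynyl)tri(propan-2-yl)silane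
Product: 16 {4-[(4-methoxybenzyl)oxy]buta-1,3-diyn-1-yl}tri(propan-2-yl)silane, via chloroalkynyl ether 13 (not isolated), via lithium acetylide 14 (not isolated), via copper acetylide 15 (not isolated)
Conditions: n-BuLi (2.1 equiv), THF, −78 → −40 °C; CuI (1.05 equiv), −40 → 0 °C; then 12, pyridine, 0 → 20 °C (kept below 25 °C)
Reagents that add atoms: none
Why: deprotonation/β-elimination and chlorine–lithium exchange give the lithium alkoxyacetylide, which after transmetalation to copper couples with the 1-bromoalkyne (Cadiot–Chodkiewicz-type heterocoupling) to the unsymmetrical diyne.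

Step 7
Reactants: 16 diynyl ether
Product: 18 {(3E)-3-iodo-4-[(4-methoxybenzyl)oxy]but-3-en-1-yn-1-yl}tri(propan-2-yl)silane, via alkenylzirconocene chloride 17 (not isolated)
Conditions: Cp2Zr(H)Cl (1.2 equiv), THF, 20 °C, dark; then I2, 0 °C
Reagents that add atoms: iodine, II
Why: hydrozirconation (syn addition of Zr–H) takes place at the electron-rich, unhindered ynol ether triple bond with hydride going to the electrophilic oxygen-bearing carbon and zirconium β to oxygen, and iodinolysis with retention gives the iodide with I trans to the alkoxy group.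

Step 8
Reactants: 18 alkenyl iodide; 7 enone
Product: 20 (1R,4S,6R)-4-[(tert-butyldimethylsilyl)oxy]-1-{(1E)-1-[(4-methoxybenzyl)oxy]-4-[tri(propan-2-yl)silyl]but-1-en-3-yn-2-yl}-3-methyl-6-(prop-1-en-2-yl)cyclohex-2-en-1-ol, via alkenyllithium 19 (not isolated)
Conditions: t-BuLi (2.05 equiv), Et2O, −78 °C; then 7, THF, −78 °C; H2O
Reagents that add atoms: none
Why: iodine–lithium exchange keeps the alkene geometry and the bulky alkenyllithium adds 1,2 to the enone from the equatorial direction, anti to the α'-isopropenyl group, giving the trans-1,2-dialkenyl carbinol (1R) that a chair oxy-Cope needs, as known for alkenylmetal additions to isopiperitenone-type enones.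

Step 9
Reactants: 20 dialkenyl carbinol
Product: 24 (1R,2Z,4S,6E,9R,10S)-4-[(tert-butyldimethylsilyl)oxy]-9-[(4-methoxybenzyl)oxy]-3,7-dimethyl-10-{[tri(propan-2-yl)silyl]ethynyl}cyclodeca-2,6-dien-1-ol, via potassium alkoxide 21 (not isolated), via potassium ynenolate 22 (not isolated), via alkynyl ketone 23 (not isolated)
Conditions: KH (1.5 equiv), 18-crown-6 (1.5 equiv), THF, 0 → 20 °C; AcOH (1.6 equiv), −78 °C; then MeOH, CeCl3·7H2O, NaBH4, −78 °C
Reagents that add atoms: none
Why: anionic oxy-Cope ring expansion through a chair transition state (both alkenyl groups and the C8 alkoxy group equatorial) forms the ten-membered ring with C1=C10 as E, carries the ring alkene over as 4Z and fixes C8 (R), the C8–O bond lying in the nodal plane of the ring-E ynenolate so that β-elimination is stereoelectronically disfavoured; kinetic protonation at C7 and Luche 1,2-reduction at C6 then both come from the open outer face of the perpendicular enolate and enone units (net syn delivery of two H across the former E-enolate), giving C7 and C6 as in the target, with the bulky silyl group keeping the proton off the alkyne terminus.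

Step 10
Reactants: 24 cyclodecadienol
Product: 25 (1R,2Z,4S,6E,9R,10S)-10-ethynyl-9-[(4-methoxybenzyl)oxy]-3,7-dimethylcyclodeca-2,6-diene-1,4-diol
Conditions: TBAF (3 equiv), THF, 0 °C → rt
Reagents that add atoms: none
Why: fluoride-mediated desilylation removes the C3 silyl ether and the alkynylsilane together, while the benzyl-type ether at C8 stays.

Step 11
Reactants: 25 ethynyl diol
Product: 26 (3S,6R,7R,8R)-3-hydroxy-8-[(4-methoxybenzyl)oxy]germacra-1(10)E,4Z,11(13)-trien-12,6-olide
Conditions: PdCl2(PPh3)2 (5 mol%), SnCl2 (5 mol%), CO (7 atm), MeCN, 65 °C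
Reagents that add atoms: carbon monoxide, [C-]#[O+]
Why: Norton-type cyclocarbonylation of a homopropargylic alcohol; the alkoxycarbonyl species formed on divalent palladium at the C6 hydroxyl adds syn across the terminal alkyne and protonolysis releases the α-methylene-γ-butyrolactone, C6 and C7 keeping their configuration (trans-fused lactone) and the masked C8 oxygen allowing only the 6,12-lactone.

Step 12
Reactants: 26 hydroxy lactone
Product: 27 (3S,6R,7R,8R)-3-(benzoyloxy)-8-[(4-methoxybenzyl)oxy]germacra-1(10)E,4Z,11(13)-trien-12,6-olide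
Conditions: BzCl (1.5 equiv), pyridine, DMAP (0.1 equiv), CH2Cl2, 0 °C → rt
Reagents that add atoms: benzoyl chloride, O=C(Cl)c1ccccc1
Why: DMAP-catalysed acylation of the only free hydroxyl (C3), with retention.

Step 13
Reactants: 27 benzoate
Product: 28 (3S,6R,7R,8R)-3-(benzoyloxy)-8-hydroxygermacra-1(10)E,4Z,11(13)-trien-12,6-olide
Conditions: DDQ (1.3 equiv), CH2Cl2/pH 7 buffer (10:1), 0 °C
Reagents that add atoms: none
Why: oxidative cleavage of the 4-methoxybenzyl ether (hydride abstraction, hemiacetal hydrolysis) frees the C8 hydroxyl; benzoate, lactone and alkenes are inert.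

Step 14
Reactants: 29 angelic acid
Product: 30 (Z)-2-methylbut-2-en-1-ol
Conditions: LiAlH4, Et2O, 0 °C
Reagents that add atoms: none
Why: aluminium hydride reduction of the unsaturated acid to the allylic alcohol; the Z alkene is neither reduced nor isomerised at 0 °C.

Step 15
Reactants: 30 angelyl alcohol
Product: 31 [(2S,3R)-2,3-dimethyloxiran-2-yl]methanol
Conditions: Ti(OiPr)4 (10 mol%), L-(+)-diethyl tartrate (12 mol%), t-BuOOH, 4 Å MS, CH2Cl2, −20 °C
Reagents that add atoms: tert-butyl hydroperoxide, CC(C)(C)OO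
Why: Sharpless asymmetric epoxidation; the L-(+)-tartrate catalyst delivers oxygen to the face that gives (2S,3R), and the syn addition to the Z alkene keeps the two methyl groups trans.

Step 16
Reactants: 31 epoxy alcohol
Product: 32 (2R,3R)-2,3-dimethyloxirane-2-carboxylic acid
Conditions: TEMPO (0.2 equiv), PhI(OAc)2 (2.2 equiv), MeCN/H2O (1:1), rt
Reagents that add atoms: water, O
Why: oxoammonium oxidation through the aldehyde hydrate gives the acid without touching the oxirane; the C2 descriptor changes from S to R only through the priority change.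

Step 17
Reactants: 32 epoxyangelic acid; 28 C8 alcohol
Product: 34 (3S,6R,7R,8R)-3-(benzoyloxy)-8-{[(2R,3R)-2,3-dimethyloxirane-2-carbonyl]oxy}germacra-1(10)E,4Z,11(13)-trien-12,6-olide, via mixed anhydride 33 (not isolated)
Conditions: 2,4,6-Cl3C6H2COCl, Et3N, toluene, rt; then 28, DMAP, rt
Reagents that add atoms: none
Why: Yamaguchi esterification through the mixed anhydride and DMAP acyl transfer; the acid has no α-hydrogen so it cannot epimerise, and C8 reacts with retention.

Step 18
Reactants: 34 diene ester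
Product: 35 CNP0324463.6
Conditions: mCPBA (1.1 equiv), NaHCO3, CH2Cl2, 0 °C
Reagents that add atoms: 3-chloroperoxybenzoic acid, O=C(OO)c1cccc(Cl)c1
Why: Prilezhaev epoxidation is chemoselective for the electron-rich C1=C10 bond (C4=C5 carries two allylic acyloxy groups, the exocyclic alkene is conjugated) and stereospecific for the E geometry; peripheral attack on the heliangolide conformer with C14 on the β face gives the (1R,10R) oxirane.

## Compound list

1 | (S)-(+)-carvone, (5S)-2-methyl-5-(prop-1-en-2-yl)cyclohex-2-en-1-one | CC1=CC[C@@H](CC1=O)C(C)=C | starting material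
2 | (1S,4S,6S)-1-methyl-4-(prop-1-en-2-yl)-7-oxabicyclo[4.1.0]heptan-2-one (oxirane trans to isopropenyl) | C[C@]12O[C@H]1C[C@@H](CC2=O)C(C)=C | intermediate
3 | hydrazone of 2 (C=N–NH2 at C2, configuration unchanged) | C[C@]12O[C@H]1C[C@@H](CC2=NN)C(C)=C | intermediate (not isolated)
4 | (1S,5R)-3-diazenyl-2-methyl-5-(prop-1-en-2-yl)cyclohex-2-en-1-ol | CC1=C(N=N)C[C@H](C[C@@H]1O)C(C)=C | intermediate (not isolated)
5 | (1S,5R)-2-methyl-5-(prop-1-en-2-yl)cyclohex-2-en-1-ol (trans-carveol) | CC1=CC[C@H](C[C@@H]1O)C(C)=C | intermediate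
6 | tert-butyl(dimethyl){[(1S,5R)-2-methyl-5-(prop-1-en-2-yl)cyclohex-2-en-1-yl]oxy}silane | CC1=CC[C@H](C[C@@H]1O[Si](C)(C)C(C)(C)C)C(C)=C | intermediate
7 | (4S,6R)-4-[(tert-butyldimethylsilyl)oxy]-3-methyl-6-(prop-1-en-2-yl)cyclohex-2-en-1-one | CC1=CC(=O)[C@H](C[C@@H]1O[Si](C)(C)C(C)(C)C)C(C)=C | intermediate
8 | 4-methoxybenzyl alcohol | COc1ccc(CO)cc1 | starting material
9 | trichloroethylene | ClC=C(Cl)Cl | starting material
10 | dichloroacetylene | ClC#CCl | intermediate (not isolated)
11 | 1-({[(E)-1,2-dichloroethenyl]oxy}methyl)-4-methoxybenzene | COc1ccc(CO/C(Cl)=C\Cl)cc1 | intermediate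
12 | (bromoethynyl)tri(propan-2-yl)silane | CC(C)[Si](C#CBr)(C(C)C)C(C)C | starting material
13 | 1-{[(chloroethynyl)oxy]methyl}-4-methoxybenzene | COc1ccc(COC#CCl)cc1 | intermediate (not isolated)
14 | lithium 2-[(4-methoxybenzyl)oxy]ethynide | [Li]C#COCc1ccc(OC)cc1 | intermediate (not isolated)
15 | copper 2-[(4-methoxybenzyl)oxy]ethynide, CuC≡COCH2C6H4OMe | [Cu]C#COCc1ccc(OC)cc1 | intermediate (not isolated)
16 | {4-[(4-methoxybenzyl)oxy]buta-1,3-diyn-1-yl}tri(propan-2-yl)silane | COc1ccc(COC#CC#C[Si](C(C)C)(C(C)C)C(C)C)cc1 | intermediate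
17 | chlorobis(cyclopentadienyl){(1E)-1-[(4-methoxybenzyl)oxy]-4-[tri(propan-2-yl)silyl]but-1-en-3-yn-2-yl}zirconium (Zr trans to O) | COc1ccc(CO/C=C(/[Zr](Cl)(C2C=CC=C2)C2C=CC=C2)C#C[Si](C(C)C)(C(C)C)C(C)C)cc1 | intermediate (not isolated)
18 | {(3E)-3-iodo-4-[(4-methoxybenzyl)oxy]but-3-en-1-yn-1-yl}tri(propan-2-yl)silane (I trans to O) | COc1ccc(CO/C=C(/I)C#C[Si](C(C)C)(C(C)C)C(C)C)cc1 | intermediate
19 | {(1Z)-1-[(4-methoxybenzyl)oxy]-4-[tri(propan-2-yl)silyl]but-1-en-3-yn-2-yl}lithium (Li trans to O) | COc1ccc(CO/C=C(/[Li])C#C[Si](C(C)C)(C(C)C)C(C)C)cc1 | intermediate (not isolated)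
20 | (1R,4S,6R)-4-[(tert-butyldimethylsilyl)oxy]-1-{(1E)-1-[(4-methoxybenzyl)oxy]-4-[tri(propan-2-yl)silyl]but-1-en-3-yn-2-yl}-3-methyl-6-(prop-1-en-2-yl)cyclohex-2-en-1-ol | CC1=C[C@](O)(/C(C#C[Si](C(C)C)(C(C)C)C(C)C)=C/OCc2ccc(OC)cc2)[C@H](C[C@@H]1O[Si](C)(C)C(C)(C)C)C(C)=C | intermediate
21 | potassium alkoxide of 20 | CC1=C[C@]([O-])(/C(C#C[Si](C(C)C)(C(C)C)C(C)C)=C/OCc2ccc(OC)cc2)[C@H](C[C@@H]1O[Si](C)(C)C(C)(C)C)C(C)=C.[K+] | intermediate (not isolated)
22 | potassium (4S,9R)-4-[(tert-butyldimethylsilyl)oxy]-9-[(4-methoxybenzyl)oxy]-3,7-dimethyl-10-{[tri(propan-2-yl)silyl]ethynyl}cyclodeca-1(10),2,6-trien-1-olate (2Z,6E; enolate double bond trans in the ring) | [K+].[O-]/C1=C(C#C[Si](C(C)C)(C(C)C)C(C)C)\[C@H](OCc2ccc(OC)cc2)C/C(C)=C/C[C@H](O[Si](C)(C)C(C)(C)C)/C(C)=C\1 | intermediate (not isolated)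
23 | (2Z,4S,6E,9R,10R)-4-[(tert-butyldimethylsilyl)oxy]-9-[(4-methoxybenzyl)oxy]-3,7-dimethyl-10-{[tri(propan-2-yl)silyl]ethynyl}cyclodeca-2,6-dien-1-one | O=C1/C=C(/C)[C@@H](O[Si](C)(C)C(C)(C)C)C/C=C(\C)C[C@@H](OCc2ccc(OC)cc2)[C@H]1C#C[Si](C(C)C)(C(C)C)C(C)C | intermediate (not isolated)
24 | (1R,2Z,4S,6E,9R,10S)-4-[(tert-butyldimethylsilyl)oxy]-9-[(4-methoxybenzyl)oxy]-3,7-dimethyl-10-{[tri(propan-2-yl)silyl]ethynyl}cyclodeca-2,6-dien-1-ol | O[C@@H]1/C=C(/C)[C@@H](O[Si](C)(C)C(C)(C)C)C/C=C(\C)C[C@@H](OCc2ccc(OC)cc2)[C@H]1C#C[Si](C(C)C)(C(C)C)C(C)C | intermediate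
25 | (1R,2Z,4S,6E,9R,10S)-10-ethynyl-9-[(4-methoxybenzyl)oxy]-3,7-dimethylcyclodeca-2,6-diene-1,4-diol | O[C@@H]1/C=C(/C)[C@@H](O)C/C=C(\C)C[C@@H](OCc2ccc(OC)cc2)[C@H]1C#C | intermediate
26 | (3S,6R,7R,8R)-3-hydroxy-8-[(4-methoxybenzyl)oxy]germacra-1(10)E,4Z,11(13)-trien-12,6-olide | C=C1C(=O)O[C@@H]2/C=C(/C)[C@@H](O)C/C=C(\C)C[C@@H](OCc3ccc(OC)cc3)[C@@H]12 | intermediate
27 | (3S,6R,7R,8R)-3-(benzoyloxy)-8-[(4-methoxybenzyl)oxy]germacra-1(10)E,4Z,11(13)-trien-12,6-olide | C=C1C(=O)O[C@@H]2/C=C(/C)[C@@H](OC(=O)c3ccccc3)C/C=C(\C)C[C@@H](OCc3ccc(OC)cc3)[C@@H]12 | intermediate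
28 | (3S,6R,7R,8R)-3-(benzoyloxy)-8-hydroxygermacra-1(10)E,4Z,11(13)-trien-12,6-olide | C=C1C(=O)O[C@@H]2/C=C(/C)[C@@H](OC(=O)c3ccccc3)C/C=C(\C)C[C@@H](O)[C@@H]12 | intermediate
29 | angelic acid, (Z)-2-methylbut-2-enoic acid | C/C=C(/C)C(=O)O | starting material
30 | (Z)-2-methylbut-2-en-1-ol | C/C=C(/C)CO | intermediate
31 | [(2S,3R)-2,3-dimethyloxiran-2-yl]methanol | OC[C@]1(C)O[C@@H]1C | intermediate
32 | (2R,3R)-2,3-dimethyloxirane-2-carboxylic acid | OC(=O)[C@]1(C)O[C@@H]1C | intermediate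
33 | (2R,3R)-2,3-dimethyloxirane-2-carboxylic 2,4,6-trichlorobenzoic anhydride | O=C(OC(=O)[C@]1(C)O[C@@H]1C)c1c(Cl)cc(Cl)cc1Cl | intermediate (not isolated)
34 | (3S,6R,7R,8R)-3-(benzoyloxy)-8-{[(2R,3R)-2,3-dimethyloxirane-2-carbonyl]oxy}germacra-1(10)E,4Z,11(13)-trien-12,6-olide | C=C1C(=O)O[C@@H]2/C=C(/C)[C@@H](OC(=O)c3ccccc3)C/C=C(\C)C[C@@H](OC(=O)[C@]3(C)O[C@@H]3C)[C@@H]12 | intermediate
35 | CNP0324463.6, (1R,3S,4Z,6R,7R,8R,10R)-3-(benzoyloxy)-1,10-epoxy-8-{[(2R,3R)-2,3-dimethyloxirane-2-carbonyl]oxy}germacra-4,11(13)-dien-12,6-olide | C=C1C(=O)O[C@@H]2/C=C(/C)[C@@H](OC(=O)c3ccccc3)C[C@H]3O[C@]3(C)C[C@@H](OC(=O)[C@]3(C)O[C@@H]3C)[C@@H]12 | target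

## Step count and risks

Total step count: 18. Longest linear sequence: 12 steps (steps 1–4, 8–13, 17 and 18, from 1 to 35).

Steps most likely to fail:

Step 4. The radical oxidant may also attack the silyloxy-bearing C–H or the isopropenyl group, giving mixtures. The fallback puts the ketone oxygen in before the transposition, so no C–H oxidation is needed. It sets out from 1: LiN(iPr)2 in THF at −78 °C followed by 2-(phenylsulfonyl)-3-phenyloxaziridine hydroxylates the kinetic α'-enolate anti to the isopropenyl group and gives trans-6-hydroxycarvone F1. Et3SiCl/imidazole gives the triethylsilyl ether F2. H2O2/NaOH in MeOH at 0 °C gives the epoxy ketone F3 (oxirane trans to isopropenyl). N2H4·H2O/AcOH (Wharton) gives the transposed allylic alcohol F4. TBSCl/imidazole gives the bis-silyl ether F5. PPTS in MeOH at 0 °C removes only the triethylsilyl group to give the allylic alcohol F6, and Dess–Martin periodinane oxidises F6 to the enone, where the fallback comes back to the route at 7.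

Step 9. The β-alkoxy α-alkynyl ketone 23 can lose the C8 alkoxide (E1cB), epimerise at C7 or slip to an allenone while base is still present at the quench. The fallback separates enolate capture from protonation. It sets out from 20: after the same KH/18-crown-6 rearrangement, Me3SiCl/Et3N at −78 °C traps the ynenolate on oxygen and the ring-E trimethylsilyl enol ether F7 is isolated. Pyridine-buffered HF·pyridine in THF at −40 °C then protonates C7 from the outer face under acid, where no enolate or alkoxide base exists, and NaBH4/CeCl3·7H2O is added to the same flask. The fallback comes back to the route at 24 (through 23).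

Step 11. The Lewis-acidic Pd/Sn system at 65 °C may ionise the two allylic alcohols or trigger transannular cyclisation of the diene. The fallback makes the lactone from an alkenyl halide under basic conditions. It sets out from 25: Mo(CO)3(CNtBu)3 (cat.) and Bu3SnH in THF at 55 °C give the internal (Markovnikov) alkenylstannane F8. I2 in CH2Cl2 at 0 °C gives the 2-iodoalkene F9. Pd(PPh3)4 (5 mol%), CO (1 atm) and Et3N in MeCN at 50 °C close the ring by oxidative addition to zerovalent palladium, CO insertion and capture of the acyl group by the C6 hydroxyl. The fallback comes back to the route at 26.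

Further compounds
F1 | step 4 | (5R,6R)-6-hydroxy-2-methyl-5-(prop-1-en-2-yl)cyclohex-2-en-1-one | CC1=CC[C@@H]([C@@H](O)C1=O)C(C)=C
F2 | step 4 | (5R,6R)-2-methyl-5-(prop-1-en-2-yl)-6-[(triethylsilyl)oxy]cyclohex-2-en-1-one | CC1=CC[C@@H]([C@@H](O[Si](CC)(CC)CC)C1=O)C(C)=C
F3 | step 4 | 1-methyl-4-(prop-1-en-2-yl)-3-[(triethylsilyl)oxy]-7-oxabicyclo[4.1.0]heptan-2-one (oxirane trans to isopropenyl) | C[C@]12O[C@H]1C[C@@H]([C@@H](O[Si](CC)(CC)CC)C2=O)C(C)=C
F4 | step 4 | (1S,4S,5R)-2-methyl-5-(prop-1-en-2-yl)-4-[(triethylsilyl)oxy]cyclohex-2-en-1-ol | CC1=C[C@H](O[Si](CC)(CC)CC)[C@H](C[C@@H]1O)C(C)=C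
F5 | step 4 | tert-butyldimethylsilyl ether of F4 (1-O-TBS, 4-O-triethylsilyl) | CC1=C[C@H](O[Si](CC)(CC)CC)[C@H](C[C@@H]1O[Si](C)(C)C(C)(C)C)C(C)=C
F6 | step 4 | (1S,4S,6R)-4-[(tert-butyldimethylsilyl)oxy]-3-methyl-6-(prop-1-en-2-yl)cyclohex-2-en-1-ol | CC1=C[C@H](O)[C@H](C[C@@H]1O[Si](C)(C)C(C)(C)C)C(C)=C
F7 | step 9 | trimethylsilyl enol ether of 23 (2Z,6E; enol double bond trans in the ring) | C[Si](C)(C)O/C1=C(C#C[Si](C(C)C)(C(C)C)C(C)C)\[C@H](OCc2ccc(OC)cc2)C/C(C)=C/C[C@H](O[Si](C)(C)C(C)(C)C)/C(C)=C\1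
F8 | step 11 | 10-[1-(tributylstannyl)ethenyl] analogue of 25 | O[C@@H]1/C=C(/C)[C@@H](O)C/C=C(\C)C[C@@H](OCc2ccc(OC)cc2)[C@H]1C(=C)[Sn](CCCC)(CCCC)CCCC
F9 | step 11 | 10-(1-iodoethenyl) analogue of 25 | O[C@@H]1/C=C(/C)[C@@H](O)C/C=C(\C)C[C@@H](OCc2ccc(OC)cc2)[C@H]1C(I)=C
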